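Which flask ends with the most X at 3.0 min, and how much does each hold?

| setting | south-west | east | north | south-east | Saturday's | Tuesday's | Monday's | Friday's | Thursday's |
|---|---|---|---|---|---|---|---|---|---|
| G | 31 mM | 31 mM | 31 mM | 62 mM | 31 mM (in portions, 4, over 80 s) | 31 mM | 31 mM | 31 mM | 31 mM (fed, over 80 s) |
| E | 32.6 mM | 22 mM | 49 mM | 32.6 mM | 32.6 mM | 32.6 mM | 32.6 mM (fed, over 80 s) | 32.6 mM | 32.6 mM |
| temperature | 20 °C | 31 °C | 20 °C | 31 °C | 25 °C | 25 °C | 25 °C |  |  |
| remark | run made earlier | run made earlier | run made earlier | run made earlier | first portion at the start, last at 80 s | everything together at the start | all else is in the flask from the start; the feed brings no volume worth counting | everything together at the start at −15 °C, warmed to 25 °C at 80 s | the addition at −15 °C, then warmed to 25 °C; the feed brings no volume worth counting |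
| time |  |  |  |  | 3.0 min | 3.0 min | 3.0 min | 3.0 min | 3.0 min |

- south-west (time / min: X / %): 0.667: 58; 1.33: 60; 2.00: 62; 2.50: 61; 3.00: 67
- east (time / min: X / %): 0.200: 35; 0.667: 43; 1.00: 38; 1.50: 41; 2.50: 42
- north (time / min: X / %): 0.200: 53; 0.333: 70; 0.667: 78; 1.33: 81; 2.50: 83
- south-east (time / min: X / %): 0.200: 41; 0.667: 39; 1.00: 37; 1.50: 39; 2.50: 37

(standard deviation of a reading: 2 percentage points)

- which flask leads in amount of X, in percent of the G charged ("all alike" within 1.5 percentage points) (Saturday's / Tuesday's / Monday's / Friday's / Thursday's / all alike)
- how much X is there at the end, in percent of the G charged: Saturday's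
- how much X is there at the end, in percent of the G charged: Tuesday's
- how much X is there at the end, in percent of the G charged: Monday's
- how much X is there at the end, in percent of the G charged: Friday's
- how much X is there at the end, in percent of the G charged: Thursday's



The runs level off short of full conversion of G, and more E lifts the plateau. So reckon in fractions of the charge: e is the E charged per G charged, x the X per G charged, and e = x + w·ln(G charged / G left), with G left taken as the charge less X.

Which numbers need knowing well? The time doesn't: north moves from 81 % at 1.33 min to 83 % at 2.50 min, a step of 2 percentage points against a scatter of 2 points. Rate constants don't enter the rule singly, and e is given as 1.05. That leaves w: at a plateau like south-west's 61 %, x moves at 20 points per unit of ln w, so w is the number to know well.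

The last readings give 0.424 for north at 20 °C and 0.532 for east at 31 °C, both read with their scatter. Taking ln w straight in temperature, I get 0.470 at 25 °C: this is the waste number, the E gone elsewhere than X per unit of that logarithm, a selectivity factor in fractions. At −15 °C the same line gives 0.205.

Two Newton steps from 0.5 give 61.7 %, then 61.0 %, my figure for Tuesday's. The rule holds no feed rate of E, so Monday's gets the same. Friday's lies between that and 76.2 %, the rule's value with the cold w throughout, so I put Friday's above Tuesday's and Monday's. Saturday's and Thursday's bring G in gradually, and the rule takes G whole, so I give them no figure and leave open whether either passes Friday's.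

The forecast names Friday's and gives Saturday's 31 %, Tuesday's 60 %, Monday's 60 %, Friday's 62 %, Thursday's 61 %, on the ground that “Cold holds do little, as almost nothing reacts until warming”. My Friday's range stands higher.

Friday's leads with 67.3 %, 5.3 points above the forecast; Tuesday's gives 62.0 %, Monday's 62.0 %, Thursday's 64.2 %, Saturday's 32.4 %.

    E + X → Z (k = 0.0552 /M/s, Ea = 40.0 kJ/mol)
    G + E → J (k = 0.264 /M/s, Ea = 51.0 kJ/mol)
    E + J → Z (k = 2.39 /M/s, Ea = 58.0 kJ/mol)
    E → Q (k = 0.0316 /s, Ea = 69.0 kJ/mol)
    G + E → X (k = 3.11 /M/s, Ea = 44.0 kJ/mol)
    (constants at 25 °C)

At its change of temperature, 1.33 min, Friday's already held X at 33.2 %. Put back into the rule, its end value gives a waste number of 0.338, between 0.205 and 0.470, while Tuesday's gives 0.445. Thursday's held X at 19.3 % at its change and works out at 0.397.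

All runs are calculated from invented constants, and the scatter is random.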